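**Retrosynthetic overview**
1. The target is traced back to a cis-fused 8β,12-γ-lactone carrying a free 3β-hydroxyl. This temporary lactone ring distinguishes O8 from O3 and carries the α-methylenation; it comes from a 3,8-diketo ester by hydrogenation of C1=C2 and two carbonyl reductions.
2. Key disconnection C9–C10 (ring B): the bicyclic 1,4-dien-3-one with a C8 ketone is traced to a monocyclic aryl silyl ether bearing an α-diazoketone chain. Alkylative dearomatization closes ring B and creates the quaternary C10.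
3. Enabling feature: in ring A the C3 oxygen is para to the methyl-bearing C10 across the C4(Me)=C5 bond, so C1–C5 plus C10 is a masked 2,4-dimethylphenol whose para carbon is C10. C9 is α to the oxygenated C8, so it can be the CH2 of an α-keto diazonium electrophile.
4. The diazoketone comes from an (R)-2-(arylmethyl)succinic half ester, made by Evans alkylation of a succinyl oxazolidinone with 2,6-dimethylbenzyl bromide. Friedel–Crafts acetylation and Baeyer–Villiger oxidation then put in the phenol oxygen.
5. Ring order: ring A is present from the start as the benzene ring; ring B forms in the key step; the temporary lactone ring forms after it and is opened in the penultimate step.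

Key step: step 8

Remark: atoms are named with eudesmane locants (ring A = C1–C5 + C10, ring B = C5–C10, C11–C13 = propenoate unit, C14 and C15 = methyls on C10 and C4); β means the face of the C10 methyl.

Step 1
Reactants: 1 (4R)-4-(propan-2-yl)-1,3-oxazolidin-2-one; 2 methyl 4-chloro-4-oxobutanoate
Product: 3 methyl 4-oxo-4-[(4R)-2-oxo-4-(propan-2-yl)-1,3-oxazolidin-3-yl]butanoate
Conditions: n-BuLi, THF, −78 °C; then 2, −78 to 0 °C
Reagents that add atoms: none
Why: N-acylation of the lithiated oxazolidinone by the acid chloride (standard loading of an Evans auxiliary) is fast at −78 °C and leaves the methyl ester untouched.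

Step 2
Reactants: 3 methyl 4-oxo-4-[(4R)-2-oxo-4-(propan-2-yl)-1,3-oxazolidin-3-yl]butanoate; 4 2-(bromomethyl)-1,3-dimethylbenzene
Product: 5 methyl (3R)-4-(2,6-dimethylphenyl)-3-{[(4R)-2-oxo-4-(propan-2-yl)-1,3-oxazolidin-3-yl]carbonyl}butanoate
Conditions: NaN(SiMe3)2, THF, −78 °C; then 4, −78 to −30 °C
Reagents that add atoms: none
Why: Evans asymmetric alkylation: NaN(SiMe3)2 deprotonates the more acidic imide α-CH2 (not the ester α-CH2) to the chelated Z enolate, and the benzylic bromide is attacked on the face opposite the isopropyl group, which should set C7 as R.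

Step 3
Reactants: 5 methyl (3R)-4-(2,6-dimethylphenyl)-3-{[(4R)-2-oxo-4-(propan-2-yl)-1,3-oxazolidin-3-yl]carbonyl}butanoate
Product: 6 methyl (3R)-4-(3-acetyl-2,6-dimethylphenyl)-3-{[(4R)-2-oxo-4-(propan-2-yl)-1,3-oxazolidin-3-yl]carbonyl}butanoate
Conditions: CH3COCl, AlCl3 (excess), CH2Cl2, 0 °C
Reagents that add atoms: acetyl chloride, CC(Cl)=O
Why: Friedel–Crafts acetylation should go to the arene position ortho to one methyl and para to the other (the future C3; its mirror position is equivalent by rotation of the 2,6-dimethylbenzyl group), the only other free position being meta to both methyls.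

Step 4
Reactants: 6 methyl (3R)-4-(3-acetyl-2,6-dimethylphenyl)-3-{[(4R)-2-oxo-4-(propan-2-yl)-1,3-oxazolidin-3-yl]carbonyl}butanoate
Product: 7 methyl (3R)-4-[3-(acetyloxy)-2,6-dimethylphenyl]-3-{[(4R)-2-oxo-4-(propan-2-yl)-1,3-oxazolidin-3-yl]carbonyl}butanoate
Conditions: mCPBA, CF3CO2H (cat.), CH2Cl2, 0 °C to rt
Reagents that add atoms: 3-chloroperoxybenzoic acid, OOC(=O)c1cccc(Cl)c1
Why: Baeyer–Villiger oxidation of the aryl methyl ketone proceeds with migration of the electron-rich, ortho-substituted aryl group in preference to methyl, turning the acetyl group into the aryl acetate that masks the C3 oxygen.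

Step 5
Reactants: 7 methyl (3R)-4-[3-(acetyloxy)-2,6-dimethylphenyl]-3-{[(4R)-2-oxo-4-(propan-2-yl)-1,3-oxazolidin-3-yl]carbonyl}butanoate
Product: 8 (2R)-2-[(3-hydroxy-2,6-dimethylphenyl)methyl]-4-methoxy-4-oxobutanoic acid
Conditions: LiOH, H2O2, THF/H2O, 0 °C; then Na2SO3 aq.; then HCl aq. to pH 3
Reagents that add atoms: hydrogen peroxide (acting as lithium hydroperoxide), OO
Why: Hydroperoxide-mediated cleavage of the N-acyl oxazolidinone (exocyclic acyl attack by LiOOH) frees the C8 carboxylic acid without epimerizing C7, and the same reagent perhydrolyses the aryl acetate far faster than it touches the unactivated methyl ester at 0 °C.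

Step 6
Reactants: 8 (2R)-2-[(3-hydroxy-2,6-dimethylphenyl)methyl]-4-methoxy-4-oxobutanoic acid
Product: 9 1-[tert-butyl(dimethyl)silyl] 4-methyl (2R)-2-({3-[tert-butyl(dimethyl)silyloxy]-2,6-dimethylphenyl}methyl)butanedioate
Conditions: t-BuMe2SiCl (2.2 equiv), imidazole, DMF, rt
Reagents that add atoms: tert-butyl(chloro)dimethylsilane, CC(C)(C)[Si](C)(C)Cl
Why: Silylation of both acidic OH groups gives the aryl silyl ether that protects the C3 oxygen and the silyl ester that is the neutral precursor of the acid chloride.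

Step 7
Reactants: 9 1-[tert-butyl(dimethyl)silyl] 4-methyl (2R)-2-({3-[tert-butyl(dimethyl)silyloxy]-2,6-dimethylphenyl}methyl)butanedioate
Product: 11 methyl (3R)-3-({3-[tert-butyl(dimethyl)silyloxy]-2,6-dimethylphenyl}methyl)-5-diazo-4-oxopentanoate, via acid chloride 10 (not isolated)
Conditions: (COCl)2, DMF (cat.), CH2Cl2, 0 °C to rt; evaporate; then CH2N2 (excess), Et2O, 0 °C
Reagents that add atoms: diazomethane, C=[N+]=[N-]
Why: Silyl esters are converted by oxalyl chloride and catalytic DMF into acid chlorides under neutral conditions (no base, so C7 and the aryl silyl ether are safe), and acylation of excess diazomethane then gives the α-diazoketone (first stage of the Arndt–Eistert sequence), a second equivalent of diazomethane removing HCl.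

Step 8
Reactants: 11 methyl (3R)-3-({3-[tert-butyl(dimethyl)silyloxy]-2,6-dimethylphenyl}methyl)-5-diazo-4-oxopentanoate
Product: 14 methyl 2-[(2R,4aS)-4a,8-dimethyl-3,7-dioxo-1,2,3,4,4a,7-hexahydronaphthalen-2-yl]acetate, via α-keto diazonium trifluoroacetate 12 (not isolated), via O-silyl cyclohexadienyl cation 13 (not isolated)
Conditions: CF3CO2H, CH2Cl2, −20 °C, short contact time; then NaHCO3 aq.
Reagents that add atoms: none
Why: Protonation of the diazo carbon by CF3CO2H gives the α-keto diazonium ion 12, whose CH2–N2 carbon (C9) is displaced in an SN2-like attack by the arene carbon para to the silyloxy group (C10), and the resulting O-silyl cyclohexadienyl cation 13 loses its silyl group to trifluoroacetate to unveil the cross-conjugated dienone. The closest known reaction type is the acid-promoted intramolecular alkylation of phenols and phenol ethers by α-diazoketones (alkylative dearomatization to cyclohexa-2,5-dienones). Ring B is the only ring closed, in the 6-exo-tet (Ar2-6) mode, while ring A changes from arene to 4-methylcyclohexa-1,4-dien-3-one. The new quaternary stereocenter C10 is controlled by C7: in the chair-like transition state the CH2CO2Me arm should sit pseudo-equatorial and point away from the arene, the alternative placing it pseudo-axial and syn to the C9–N2 axis, so that the C10 methyl ends up cis to the C7 side chain (C7 R, C10 S in 14, the spatial arrangement of the target). The step needs attack at the para carbon C10 and not at the ortho carbon C4, both being methyl-bearing ipso positions that would give six-membered rings; the para position has the larger coefficient and leads to the more stable para-quinoid cation, and C4 is flanked on both sides and shielded by the neighbouring OSiMe2t-Bu group, whereas C10 has the unsubstituted C1–H as neighbour.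

Step 9
Reactants: 14 methyl 2-[(2R,4aS)-4a,8-dimethyl-3,7-dioxo-1,2,3,4,4a,7-hexahydronaphthalen-2-yl]acetate
Product: 15 methyl 2-[(2R,4aR)-4a,8-dimethyl-3,7-dioxo-1,2,3,4,4a,5,6,7-octahydronaphthalen-2-yl]acetate
Conditions: H2 (1 atm), RhCl(PPh3)3 (cat.), benzene/EtOH, rt
Reagents that add atoms: none
Why: Homogeneous hydrogenation with RhCl(PPh3)3 should reduce the disubstituted C1=C2 bond of the cross-conjugated dienone and leave the tetrasubstituted C4=C5 bond, both ketones and the ester untouched, as is typical for 1,4-dien-3-ones (the C10 descriptor changes to R only because the priorities change).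

Step 10
Reactants: 15 methyl 2-[(2R,4aR)-4a,8-dimethyl-3,7-dioxo-1,2,3,4,4a,5,6,7-octahydronaphthalen-2-yl]acetate
Product: 17 (3aR,8aR,9aR)-5,8a-dimethyl-3a,4,7,8,8a,9-hexahydronaphtho[2,3-b]furan-2,6(3H,9aH)-dione, via 8β-hydroxy ester 16 (not isolated)
Conditions: LiBH(s-Bu)3 (1.05 equiv), THF, −78 °C; HCl aq.; then TsOH·H2O (cat.), CH2Cl2, rt
Reagents that add atoms: none
Why: The bulky hydride should reduce the saturated C8 ketone faster than the hindered β,β-disubstituted C3 enone and attack from the equatorial α-direction, the axial β-face being blocked by the syn-axial C10 methyl, to give the axial 8β-alcohol (C8 R), which closes the cis-fused γ-lactone onto the neighbouring equatorial CH2CO2Me arm under acid catalysis (lactonization).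

Step 11
Reactants: 17 (3aR,8aR,9aR)-5,8a-dimethyl-3a,4,7,8,8a,9-hexahydronaphtho[2,3-b]furan-2,6(3H,9aH)-dione
Product: 18 (3aR,6S,8aR,9aR)-6-hydroxy-5,8a-dimethyl-3a,4,6,7,8,8a,9,9a-octahydronaphtho[2,3-b]furan-2(3H)-one
Conditions: NaBH4, CeCl3·7H2O, MeOH, −78 to −40 °C
Reagents that add atoms: none
Why: Luche reduction gives 1,2-reduction of the enone without touching the lactone, hydride adding axially from the α-face opposite the C10 methyl to give the pseudo-equatorial 3β-alcohol (C3 S).

Step 12
Reactants: 18 (3aR,6S,8aR,9aR)-6-hydroxy-5,8a-dimethyl-3a,4,6,7,8,8a,9,9a-octahydronaphtho[2,3-b]furan-2(3H)-one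
Product: 21 (3aR,6S,8aR,9aR)-6-hydroxy-5,8a-dimethyl-3-methylidene-3a,4,6,7,8,8a,9,9a-octahydronaphtho[2,3-b]furan-2(3H)-one, via Mannich base 19 (not isolated), via trimethylammonium iodide 20 (not isolated)
Conditions: LiN(i-Pr)2 (2.2 equiv), THF, −78 °C; CH2=NMe2+ I−, −78 to 0 °C; aqueous work-up; then MeI, MeOH, rt; then NaHCO3 aq./CH2Cl2, rt
Reagents that add atoms: dimethylmethylideneammonium iodide (Eschenmoser's salt), C=[N+](C)C.[I-]
Why: α-Methylenation of the lactone through its enolate (as the dianion, the C3 alkoxide forming first): Mannich reaction with the iminium salt, exhaustive N-methylation and E1cB elimination of trimethylamine install the exocyclic C11=C13 bond, the configuration at C11 of 19 and 20 being of no consequence.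

Step 13
Reactants: 21 (3aR,6S,8aR,9aR)-6-hydroxy-5,8a-dimethyl-3-methylidene-3a,4,6,7,8,8a,9,9a-octahydronaphtho[2,3-b]furan-2(3H)-one
Product: 22 (3aR,6S,8aR,9aR)-5,8a-dimethyl-3-methylidene-2-oxo-2,3,3a,4,6,7,8,8a,9,9a-decahydronaphtho[2,3-b]furan-6-yl 2-methylpropanoate
Conditions: (CH3)2CHCOCl, pyridine, DMAP (cat.), CH2Cl2, 0 °C
Reagents that add atoms: 2-methylpropanoyl chloride, CC(C)C(Cl)=O
Why: DMAP-catalysed acylation of the unhindered pseudo-equatorial allylic alcohol installs the C3 isobutyrate with retention at C3 while O8 is still tied up in the lactone.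

Step 14
Reactants: 22 (3aR,6S,8aR,9aR)-5,8a-dimethyl-3-methylidene-2-oxo-2,3,3a,4,6,7,8,8a,9,9a-decahydronaphtho[2,3-b]furan-6-yl 2-methylpropanoate
Product: 24 methyl 2-[(2R,3R,4aR,7S)-3-hydroxy-4a,8-dimethyl-7-(2-methylpropanoyloxy)-1,2,3,4,4a,5,6,7-octahydronaphthalen-2-yl]prop-2-enoate, via potassium carboxylate 23 (not isolated)
Conditions: KOH (1.0 equiv), THF/H2O, 0 °C; evaporate; then MeI, DMF, 0 °C to rt; used crude at once
Reagents that add atoms: potassium hydroxide, [K+].[OH-]; iodomethane, CI
Why: Saponification of the γ-lactone by one equivalent of hydroxide should be much faster than that of the hindered secondary isobutyrate (the ring holds the ester in its more reactive E geometry), and SN2 O-methylation of the carboxylate with iodomethane, in the absence of acid or excess base, gives the open γ-hydroxy α-methylene ester, a type of compound that persists under neutral conditions.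

Step 15
Reactants: 24 methyl 2-[(2R,3R,4aR,7S)-3-hydroxy-4a,8-dimethyl-7-(2-methylpropanoyloxy)-1,2,3,4,4a,5,6,7-octahydronaphthalen-2-yl]prop-2-enoate
Product: 25 methyl 2-[(2R,3R,4aR,7S)-3-(acetyloxy)-4a,8-dimethyl-7-(2-methylpropanoyloxy)-1,2,3,4,4a,5,6,7-octahydronaphthalen-2-yl]prop-2-enoate
Conditions: Ac2O, DMAP (cat.), pyridine, CH2Cl2, 0 °C
Reagents that add atoms: acetic anhydride, CC(=O)OC(C)=O
Why: DMAP-catalysed acetylation of the axial 8β-hydroxyl with excess anhydride, run immediately on crude 24, should outpace relactonization and completes the target with all four stereocenters (C3 S, C7 R, C8 R, C10 R) unchanged.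

**Compound list**
1 | (4R)-4-(propan-2-yl)-1,3-oxazolidin-2-one | CC(C)[C@@H]1COC(=O)N1 | starting material
2 | methyl 4-chloro-4-oxobutanoate | COC(=O)CCC(Cl)=O | starting material
3 | methyl 4-oxo-4-[(4R)-2-oxo-4-(propan-2-yl)-1,3-oxazolidin-3-yl]butanoate | COC(=O)CCC(=O)N1[C@H](C(C)C)COC1=O | intermediate
4 | 2-(bromomethyl)-1,3-dimethylbenzene (2,6-dimethylbenzyl bromide) | Cc1cccc(C)c1CBr | starting material
5 | methyl (3R)-4-(2,6-dimethylphenyl)-3-{[(4R)-2-oxo-4-(propan-2-yl)-1,3-oxazolidin-3-yl]carbonyl}butanoate | COC(=O)C[C@@H](Cc1c(C)cccc1C)C(=O)N1[C@H](C(C)C)COC1=O | intermediate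
6 | methyl (3R)-4-(3-acetyl-2,6-dimethylphenyl)-3-{[(4R)-2-oxo-4-(propan-2-yl)-1,3-oxazolidin-3-yl]carbonyl}butanoate | COC(=O)C[C@@H](Cc1c(C)ccc(C(C)=O)c1C)C(=O)N1[C@H](C(C)C)COC1=O | intermediate
7 | methyl (3R)-4-[3-(acetyloxy)-2,6-dimethylphenyl]-3-{[(4R)-2-oxo-4-(propan-2-yl)-1,3-oxazolidin-3-yl]carbonyl}butanoate | COC(=O)C[C@@H](Cc1c(C)ccc(OC(C)=O)c1C)C(=O)N1[C@H](C(C)C)COC1=O | intermediate
8 | (2R)-2-[(3-hydroxy-2,6-dimethylphenyl)methyl]-4-methoxy-4-oxobutanoic acid | COC(=O)C[C@@H](Cc1c(C)ccc(O)c1C)C(=O)O | intermediate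
9 | 1-[tert-butyl(dimethyl)silyl] 4-methyl (2R)-2-({3-[tert-butyl(dimethyl)silyloxy]-2,6-dimethylphenyl}methyl)butanedioate | COC(=O)C[C@@H](Cc1c(C)ccc(O[Si](C)(C)C(C)(C)C)c1C)C(=O)O[Si](C)(C)C(C)(C)C | intermediate
10 | methyl (3R)-3-(chlorocarbonyl)-4-{3-[tert-butyl(dimethyl)silyloxy]-2,6-dimethylphenyl}butanoate (acid chloride, not isolated) | COC(=O)C[C@@H](Cc1c(C)ccc(O[Si](C)(C)C(C)(C)C)c1C)C(Cl)=O | intermediate
11 | methyl (3R)-3-({3-[tert-butyl(dimethyl)silyloxy]-2,6-dimethylphenyl}methyl)-5-diazo-4-oxopentanoate | COC(=O)C[C@@H](Cc1c(C)ccc(O[Si](C)(C)C(C)(C)C)c1C)C(=O)C=[N+]=[N-] | intermediate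
12 | (4R)-4-({3-[tert-butyl(dimethyl)silyloxy]-2,6-dimethylphenyl}methyl)-6-methoxy-2,6-dioxohexane-1-diazonium trifluoroacetate (α-keto diazonium salt, not isolated) | COC(=O)C[C@@H](Cc1c(C)ccc(O[Si](C)(C)C(C)(C)C)c1C)C(=O)C[N+]#N.[O-]C(=O)C(F)(F)F | intermediate
13 | O-tert-butyl(dimethyl)silyl oxocarbenium (cyclohexadienyl) cation of 14 at the C3 oxygen, (2R,4aS), trifluoroacetate (not isolated) | COC(=O)C[C@H]1CC2=C(C)C(=[O+][Si](C)(C)C(C)(C)C)C=C[C@]2(C)CC1=O.[O-]C(=O)C(F)(F)F | intermediate
14 | methyl 2-[(2R,4aS)-4a,8-dimethyl-3,7-dioxo-1,2,3,4,4a,7-hexahydronaphthalen-2-yl]acetate (C3 dienone, C8 ketone; C7 R, C10 S) | COC(=O)C[C@H]1CC2=C(C)C(=O)C=C[C@]2(C)CC1=O | intermediate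
15 | methyl 2-[(2R,4aR)-4a,8-dimethyl-3,7-dioxo-1,2,3,4,4a,5,6,7-octahydronaphthalen-2-yl]acetate | COC(=O)C[C@H]1CC2=C(C)C(=O)CC[C@]2(C)CC1=O | intermediate
16 | methyl 2-[(2R,3R,4aR)-3-hydroxy-4a,8-dimethyl-7-oxo-1,2,3,4,4a,5,6,7-octahydronaphthalen-2-yl]acetate (8β-hydroxy ester, not isolated) | COC(=O)C[C@H]1CC2=C(C)C(=O)CC[C@]2(C)C[C@H]1O | intermediate
17 | (3aR,8aR,9aR)-5,8a-dimethyl-3a,4,7,8,8a,9-hexahydronaphtho[2,3-b]furan-2,6(3H,9aH)-dione (cis-fused 8β,12-lactone, C3 enone) | O=C1C[C@H]2CC3=C(C)C(=O)CC[C@]3(C)C[C@H]2O1 | intermediate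
18 | (3aR,6S,8aR,9aR)-6-hydroxy-5,8a-dimethyl-3a,4,6,7,8,8a,9,9a-octahydronaphtho[2,3-b]furan-2(3H)-one | O=C1C[C@H]2CC3=C(C)[C@@H](O)CC[C@]3(C)C[C@H]2O1 | intermediate
19 | 3-[(dimethylamino)methyl] derivative of 18 (Mannich base, epimers at C11, not isolated) | O=C1C(CN(C)C)[C@H]2CC3=C(C)[C@@H](O)CC[C@]3(C)C[C@H]2O1 | intermediate
20 | trimethylammonium iodide of 19 (epimers at C11, not isolated) | O=C1C(C[N+](C)(C)C)[C@H]2CC3=C(C)[C@@H](O)CC[C@]3(C)C[C@H]2O1.[I-] | intermediate
21 | (3aR,6S,8aR,9aR)-6-hydroxy-5,8a-dimethyl-3-methylidene-3a,4,6,7,8,8a,9,9a-octahydronaphtho[2,3-b]furan-2(3H)-one | C=C1[C@H]2CC3=C(C)[C@@H](O)CC[C@]3(C)C[C@H]2OC1=O | intermediate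
22 | (3aR,6S,8aR,9aR)-5,8a-dimethyl-3-methylidene-2-oxo-2,3,3a,4,6,7,8,8a,9,9a-decahydronaphtho[2,3-b]furan-6-yl 2-methylpropanoate | C=C1[C@H]2CC3=C(C)[C@@H](OC(=O)C(C)C)CC[C@]3(C)C[C@H]2OC1=O | intermediate
23 | potassium 2-[(2R,3R,4aR,7S)-3-hydroxy-4a,8-dimethyl-7-(2-methylpropanoyloxy)-1,2,3,4,4a,5,6,7-octahydronaphthalen-2-yl]prop-2-enoate (not isolated) | C=C(C(=O)[O-])[C@H]1CC2=C(C)[C@@H](OC(=O)C(C)C)CC[C@]2(C)C[C@H]1O.[K+] | intermediate
24 | methyl 2-[(2R,3R,4aR,7S)-3-hydroxy-4a,8-dimethyl-7-(2-methylpropanoyloxy)-1,2,3,4,4a,5,6,7-octahydronaphthalen-2-yl]prop-2-enoate | C=C(C(=O)OC)[C@H]1CC2=C(C)[C@@H](OC(=O)C(C)C)CC[C@]2(C)C[C@H]1O | intermediate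
25 | methyl 2-[(2R,3R,4aR,7S)-3-(acetyloxy)-4a,8-dimethyl-7-(2-methylpropanoyloxy)-1,2,3,4,4a,5,6,7-octahydronaphthalen-2-yl]prop-2-enoate (CNP0127901.1) | C=C(C(=O)OC)[C@H]1CC2=C(C)[C@@H](OC(=O)C(C)C)CC[C@]2(C)C[C@H]1OC(C)=O | target

**Summary**
Total step count: 15. Longest linear sequence: 15 steps (from 1 to 25).

**Steps most likely to fail**

1. Step 8 (key step). What may go wrong: competing ipso attack at the ortho carbon C4 (giving a linearly conjugated 2,4-dienone), erosion of facial selectivity at C10, interception of the diazonium ion by trifluoroacetate, or acid-induced dienone–phenol rearrangement of the product. Diastereomers at C10 would have to be separated before any base treatment, because epimerization at C7 of the wrong isomer would produce the enantiomeric series. Fallback (anionic instead of cationic ring closure, by known phenolate para-alkylation chemistry): diazoketone 11 is treated with dry HCl in Et2O to give the α-chloroketone F1. Bu4NF in dilute THF then cleaves the aryl silyl ether to the tetrabutylammonium phenolate F2, which should close ring B by intramolecular SN2 C-alkylation at its para carbon C10 and so comes back to the route at 14.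

2. Step 14. What may go wrong: hydroxide also cleaving the C3 isobutyrate, adding to the exocyclic methylene, or leaving free base that triggers oxa-Michael closure or relactonization during the methylation. Fallback (hydrolyse first, then differentiate the two hydroxyls by site-selective acylation): hydroxy lactone 21, which carries no other ester, is saponified with KOH to the potassium dihydroxy carboxylate F3 and methylated with iodomethane in DMF to the diol ester F4. One equivalent of 2-methylpropanoic anhydride with catalytic DMAP at −40 °C should then acylate the exposed pseudo-equatorial allylic 3β-hydroxyl in preference to the axial 8β-hydroxyl, which is screened by the syn-axial C10 methyl, and so comes back to the route at 24.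

3. Step 15. What may go wrong: relactonization of the γ-hydroxy ester (loss of methanol, back to 22) outrunning acetylation of the hindered axial hydroxyl under the basic acylation conditions. Fallback (trap first, exchange later): crude 24 is silylated at −78 °C with Et3SiOSO2CF3 and 2,6-lutidine, conditions under which a hindered hydroxyl is capped quickly while lactonization is frozen, to give the 8-O-triethylsilyl ether F5. Ac2O with catalytic Cu(OTf)2 in CH2Cl2 should then exchange the silyl ether directly for the acetate, without a free γ-hydroxy ester being exposed to base, and so comes back to the route at 25.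

**Further compounds**
F1 | step 8 | methyl (3R)-3-({3-[tert-butyl(dimethyl)silyloxy]-2,6-dimethylphenyl}methyl)-5-chloro-4-oxopentanoate | COC(=O)C[C@@H](Cc1c(C)ccc(O[Si](C)(C)C(C)(C)C)c1C)C(=O)CCl
F2 | step 8 | tetrabutylammonium 3-[(2R)-2-(chloroacetyl)-4-methoxy-4-oxobutyl]-2,4-dimethylphenolate | COC(=O)C[C@@H](Cc1c(C)ccc([O-])c1C)C(=O)CCl.CCCC[N+](CCCC)(CCCC)CCCC
F3 | step 14 | potassium 2-[(2R,3R,4aR,7S)-3,7-dihydroxy-4a,8-dimethyl-1,2,3,4,4a,5,6,7-octahydronaphthalen-2-yl]prop-2-enoate | C=C(C(=O)[O-])[C@H]1CC2=C(C)[C@@H](O)CC[C@]2(C)C[C@H]1O.[K+]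
F4 | step 14 | methyl 2-[(2R,3R,4aR,7S)-3,7-dihydroxy-4a,8-dimethyl-1,2,3,4,4a,5,6,7-octahydronaphthalen-2-yl]prop-2-enoate | C=C(C(=O)OC)[C@H]1CC2=C(C)[C@@H](O)CC[C@]2(C)C[C@H]1O
F5 | step 15 | methyl 2-[(2R,3R,4aR,7S)-4a,8-dimethyl-7-(2-methylpropanoyloxy)-3-(triethylsilyloxy)-1,2,3,4,4a,5,6,7-octahydronaphthalen-2-yl]prop-2-enoate | C=C(C(=O)OC)[C@H]1CC2=C(C)[C@@H](OC(=O)C(C)C)CC[C@]2(C)C[C@H]1O[Si](CC)(CC)CC
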